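The 17-membered ring is opened at the diaryl ether between C5 of ring A (the trioxygenated ring) and the oxygen on ring B (the para-phenylene). Ring A carries oxygen on C3, C4 and C5, so C3 and C5 are mirror-related across the C4 hydroxyl and can both start as C–Br in a 4-alkyl-2,6-dibromophenol. Anodic oxidation of that phenol lets the ring B phenol oxygen bond to one brominated ortho carbon and closes the macrocycle in one operation; the remaining bromine later becomes the C3 oxygen. The substrate is an open-chain bibenzyl–O–bibenzyl carrying a 2,6-dibromophenol (ring A) and a 2,6-dichlorophenol (ring B), with the ring C–O–ring D ether already present.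

Key step: step 12

Ring labels: ring A = the ring with oxygen at C3, C4 and C5 (C1 carries the ethylene bridge to ring D); ring B = the para-phenylene; ring C = the 2-aryloxy-3,4-dioxygenated ring; ring D = the ortho-phenylene. MOM = methoxymethyl.

Remark: the target has no stereocentre. The Wittig alkenes are carried as E/Z mixtures and written without geometry, because both are saturated in step 10.

Assumption: in methanol the electrolysis is taken to stop at the macrocyclic para-quinol methyl ether (bromide lost from the first adduct, methanol added at the para carbon), which zinc then reduces to the phenol.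

Design note: the two benzylic arms must be attached one after the other. The free phenol of the ring C aldehyde is used as the handle: the ring B arm is attached first, the ring D ether second, the ring A arm last. Both halophenols travel as MOM ethers.

Step 1
Reactants: 1 3,5-dichloro-4-hydroxybenzaldehyde
Product: 2 3,5-dichloro-4-(methoxymethoxy)benzaldehyde
Conditions: MOMCl, iPr2NEt, CH2Cl2, 0 °C → rt
Reagents that add atoms: chloromethyl methyl ether, COCCl
Why: Williamson-type O-alkylation of the acidic phenol with an α-chloro ether should be fast and masks the phenol, so that it can neither quench the ylide in step 4 nor compete as nucleophile in step 5.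

Step 2
Reactants: 3 2-hydroxy-3,4-dimethoxybenzaldehyde
Product: 4 6-(hydroxymethyl)-2,3-dimethoxyphenol
Conditions: NaBH4, MeOH, 0 °C
Reagents that add atoms: none
Why: Borohydride reduction of the aryl aldehyde to the benzylic alcohol is chemoselective and tolerates the free ortho phenol.

Step 3
Reactants: 4 6-(hydroxymethyl)-2,3-dimethoxyphenol
Product: 5 (2-hydroxy-3,4-dimethoxybenzyl)triphenylphosphonium bromide
Conditions: PPh3·HBr, MeCN, reflux
Reagents that add atoms: triphenylphosphine hydrobromide, [Br-].c1ccc(cc1)[PH+](c1ccccc1)c1ccccc1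
Why: The electron-rich ortho-hydroxy/para-methoxy benzylic alcohol ionises under the mild acid and PPh3 traps the benzylic cation, the standard acid-mediated conversion of benzylic alcohols into phosphonium salts.

Step 4
Reactants: 5 (2-hydroxy-3,4-dimethoxybenzyl)triphenylphosphonium bromide; 2 3,5-dichloro-4-(methoxymethoxy)benzaldehyde
Product: 6 6-{2-[3,5-dichloro-4-(methoxymethoxy)phenyl]ethenyl}-2,3-dimethoxyphenol (E/Z mixture)
Conditions: KOtBu (2.2 equiv) added to 5 + 2, THF, 0 °C → rt
Reagents that add atoms: none
Why: Wittig olefination in which two equivalents of base give the phenoxide ylide, which should add to the electron-poor aldehyde 2; the alkene geometry is irrelevant because the double bond is saturated in step 10.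

Step 5
Reactants: 6 6-{2-[3,5-dichloro-4-(methoxymethoxy)phenyl]ethenyl}-2,3-dimethoxyphenol; 7 2-fluorobenzaldehyde
Product: 8 2-(6-{2-[3,5-dichloro-4-(methoxymethoxy)phenyl]ethenyl}-2,3-dimethoxyphenoxy)benzaldehyde (E/Z mixture)
Conditions: K2CO3, DMF, 110 °C
Reagents that add atoms: none
Why: SNAr by addition–elimination, in which the ortho formyl group activates the C–F carbon toward the ring C phenoxide while the unactivated C–Cl bonds and the MOM acetal are inert to carbonate.

Step 6
Reactants: 9 3,5-dibromo-4-hydroxybenzaldehyde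
Product: 10 3,5-dibromo-4-(methoxymethoxy)benzaldehyde
Conditions: MOMCl, iPr2NEt, CH2Cl2, 0 °C → rt
Reagents that add atoms: chloromethyl methyl ether, COCCl
Why: The same Williamson-type acetal formation caps the ring A phenol, which otherwise would let the derived para-hydroxybenzyl phosphonium salt collapse to a quinone methide under base.

Step 7
Reactants: 10 3,5-dibromo-4-(methoxymethoxy)benzaldehyde
Product: 11 [3,5-dibromo-4-(methoxymethoxy)phenyl]methanol
Conditions: NaBH4, MeOH/THF, 0 °C
Reagents that add atoms: none
Why: Borohydride reduction of the aldehyde leaves aryl bromides and the acetal untouched.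

Step 8
Reactants: 11 [3,5-dibromo-4-(methoxymethoxy)phenyl]methanol
Product: 13 [3,5-dibromo-4-(methoxymethoxy)benzyl]triphenylphosphonium bromide, via benzylic bromide 12 (not isolated)
Conditions: CBr4 (1.1 equiv), PPh3 (2.3 equiv), MeCN, 0 °C → rt; then reflux
Reagents that add atoms: carbon tetrabromide, BrC(Br)(Br)Br; triphenylphosphine, c1ccc(cc1)P(c1ccccc1)c1ccccc1
Why: Appel bromination is neutral, so the MOM acetal survives, and the surplus PPh3 then quaternises the benzylic bromide by SN2 on heating.

Step 9
Reactants: 8 2-(6-{2-[3,5-dichloro-4-(methoxymethoxy)phenyl]ethenyl}-2,3-dimethoxyphenoxy)benzaldehyde; 13 [3,5-dibromo-4-(methoxymethoxy)benzyl]triphenylphosphonium bromide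
Product: 14 open-chain bis-stilbene 1,3-dibromo-5-{2-[2-(6-{2-[3,5-dichloro-4-(methoxymethoxy)phenyl]ethenyl}-2,3-dimethoxyphenoxy)phenyl]ethenyl}-2-(methoxymethoxy)benzene (E/Z mixture at both alkenes)
Conditions: KOtBu (1.1 equiv) added to 8 + 13, THF, 0 °C → rt
Reagents that add atoms: none
Why: Wittig olefination of the non-enolisable aryl aldehyde with the semi-stabilised benzylic ylide formed in situ; both alkenes are reduced next, so the E/Z outcome does not matter.

Step 10
Reactants: 14 open-chain bis-stilbene
Product: 15 1,3-dibromo-5-{2-[2-(6-{2-[3,5-dichloro-4-(methoxymethoxy)phenyl]ethyl}-2,3-dimethoxyphenoxy)phenyl]ethyl}-2-(methoxymethoxy)benzene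
Conditions: TsNHNH2 (excess, in portions), NaOAc, DME/H2O, reflux
Reagents that add atoms: none
Why: Diimide reduction delivers H2 to both stilbene C=C bonds in a concerted syn transfer and leaves the four aryl–halogen bonds intact, which catalytic hydrogenation would not.

Step 11
Reactants: 15 bis-MOM bis-bibenzyl
Product: 16 2,6-dibromo-4-{2-[2-(6-[2-(3,5-dichloro-4-hydroxyphenyl)ethyl]-2,3-dimethoxyphenoxy)phenyl]ethyl}phenol (open-chain dibromophenol–dichlorophenol)
Conditions: HCl (3 M aq), MeOH/THF, 50 °C
Reagents that add atoms: none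
Why: Acid-catalysed acetal cleavage (transacetalisation to dimethoxymethane) frees both phenols and does not affect aryl methyl ethers, the diaryl ether or the C–halogen bonds.

Step 12
Reactants: 16 open-chain dibromophenol–dichlorophenol
Product: 18 macrocyclic 2-aryloxy-6-bromophenol (ring A 3-Br/4-OH/5-OAr; ring B 2,6-dichloro at the ether oxygen; ring C 3,4-dimethoxy), via para-quinol methyl ether 17 (not isolated)
Conditions: Pt anode, Pt cathode, undivided cell, 0.1 M LiClO4 in MeOH, substrate ca. 1 mM, constant current at low current density (anode kept below ca. +1.2 V vs SCE), ca. 2.2 F/mol, rt; then AcOH, Zn dust, rt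
Reagents that add atoms: methanol, CO (its methoxy group is carried only by intermediate 17 and is lost again on reduction)
Why: At the anode the ring A phenol is oxidised by two electrons with loss of its proton to a phenoxenium cation, the ring B phenol oxygen adds to one bromine-bearing ortho carbon, bromide departs, methanol caps the para carbon to give dienone 17, and zinc in acetic acid reduces 17 to the aromatic phenol with loss of methanol. The closest known reaction type is the oxidative coupling of 2,6-dihalophenols (at an anode or with Tl(NO3)3, then zinc) used to close macrocyclic 2-aryloxyphenol ethers of the isodityrosine family. Ring closure is a head-to-tail macroetherification in which the phenol oxygen at one terminus of the chain attacks a ring carbon at the other and forms the 17-membered ring, favoured by high dilution. Product 18 has no stereocentre, and the quaternary carbon of 17 is a transient racemic centre that the reduction erases. The step needs chemoselectivity between the two phenols and a single site of attack: bromine substitution makes ring A the more easily oxidised phenol and leaves the chlorinated ring B as the nucleophile, the two ortho positions of ring A are identical, and with all four ortho positions halogenated no carbon–carbon coupling can occur there. Cation that is only capped by methanol before cyclising is returned to 16 by the zinc treatment, so that pathway costs conversion and not material.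

Step 13
Reactants: 18 macrocyclic 2-aryloxy-6-bromophenol
Product: 19 macrocyclic methoxyphenol (ring A 3-OMe/4-OH/5-OAr; ring B 2,6-dichloro; ring C 3,4-dimethoxy)
Conditions: NaOMe (10 equiv), CuBr (0.2 equiv), DMF/MeOH, 110 °C, argon, sealed tube
Reagents that add atoms: sodium methoxide, [Na+].[O-]C
Why: Ullmann-type copper-catalysed methoxylation replaces the bromide ortho to the phenoxide, the reaction class that turns 2-bromo-4-alkylphenols into guaiacols, while aryl chlorides are far less reactive toward monovalent copper at this temperature.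

Step 14
Reactants: 19 macrocyclic methoxyphenol
Product: 20 dechlorinated macrocycle (ring A 3-OMe/4-OH/5-OAr; ring B unsubstituted para-phenylene; ring C 3,4-dimethoxy)
Conditions: H2 (1 atm), Pd/C (10%), Et3N, MeOH/EtOAc, rt
Reagents that add atoms: none
Why: Palladium-catalysed hydrogenolysis (hydrodechlorination) removes both aryl C–Cl bonds with the amine as HCl acceptor, and diaryl ethers, methyl ethers and the bibenzyl C–C bonds are not cleaved under these conditions.

Step 15
Reactants: 20 dechlorinated macrocycle
Product: 21 CNP0114693.0 (target; ring A 3,4-dihydroxy-5-aryloxy; ring C 2-aryloxy-3,4-dihydroxy)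
Conditions: BBr3 (excess), CH2Cl2, −78 °C → rt; then H2O, 0 °C
Reagents that add atoms: none
Why: Lewis-acid ether cleavage in which BBr3 complexes each methoxy oxygen and bromide removes the methyl group by SN2, whereas the two diaryl ether oxygens carry no sp3 carbon and survive.

Compound list
1 | 3,5-dichloro-4-hydroxybenzaldehyde | O=Cc1cc(Cl)c(O)c(Cl)c1 | starting material
2 | 3,5-dichloro-4-(methoxymethoxy)benzaldehyde | O=Cc1cc(Cl)c(OCOC)c(Cl)c1 | intermediate
3 | 2-hydroxy-3,4-dimethoxybenzaldehyde | COc1ccc(C=O)c(O)c1OC | starting material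
4 | 6-(hydroxymethyl)-2,3-dimethoxyphenol | COc1ccc(CO)c(O)c1OC | intermediate
5 | (2-hydroxy-3,4-dimethoxybenzyl)triphenylphosphonium bromide | COc1ccc(C[P+](c2ccccc2)(c2ccccc2)c2ccccc2)c(O)c1OC.[Br-] | intermediate
6 | 6-{2-[3,5-dichloro-4-(methoxymethoxy)phenyl]ethenyl}-2,3-dimethoxyphenol, E/Z mixture | COc1ccc(C=Cc2cc(Cl)c(OCOC)c(Cl)c2)c(O)c1OC | intermediate
7 | 2-fluorobenzaldehyde | O=Cc1ccccc1F | starting material
8 | 2-(6-{2-[3,5-dichloro-4-(methoxymethoxy)phenyl]ethenyl}-2,3-dimethoxyphenoxy)benzaldehyde, E/Z mixture | COc1ccc(C=Cc2cc(Cl)c(OCOC)c(Cl)c2)c(Oc2ccccc2C=O)c1OC | intermediate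
9 | 3,5-dibromo-4-hydroxybenzaldehyde | O=Cc1cc(Br)c(O)c(Br)c1 | starting material
10 | 3,5-dibromo-4-(methoxymethoxy)benzaldehyde | O=Cc1cc(Br)c(OCOC)c(Br)c1 | intermediate
11 | [3,5-dibromo-4-(methoxymethoxy)phenyl]methanol | OCc1cc(Br)c(OCOC)c(Br)c1 | intermediate
12 | 1,3-dibromo-5-(bromomethyl)-2-(methoxymethoxy)benzene | BrCc1cc(Br)c(OCOC)c(Br)c1 | intermediate (not isolated)
13 | [3,5-dibromo-4-(methoxymethoxy)benzyl]triphenylphosphonium bromide | COCOc1c(Br)cc(C[P+](c2ccccc2)(c2ccccc2)c2ccccc2)cc1Br.[Br-] | intermediate
14 | open-chain bis-stilbene with MOM-protected dibromophenol (ring A) and dichlorophenol (ring B), E/Z mixture at both alkenes | COCOc1c(Br)cc(C=Cc2ccccc2Oc2c(OC)c(OC)ccc2C=Cc2cc(Cl)c(OCOC)c(Cl)c2)cc1Br | intermediate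
15 | open-chain bis-bibenzyl with both halophenols as MOM ethers | COCOc1c(Br)cc(CCc2ccccc2Oc2c(OC)c(OC)ccc2CCc2cc(Cl)c(OCOC)c(Cl)c2)cc1Br | intermediate
16 | 2,6-dibromo-4-{2-[2-(6-[2-(3,5-dichloro-4-hydroxyphenyl)ethyl]-2,3-dimethoxyphenoxy)phenyl]ethyl}phenol | Oc1c(Br)cc(cc1Br)CCc1ccccc1Oc1c(OC)c(OC)ccc1CCc1cc(Cl)c(O)c(Cl)c1 | intermediate
17 | macrocyclic para-quinol methyl ether: ring A as a 6-bromo-4-methoxycyclohexa-2,5-dien-1-one whose C2 is bonded to the ring B oxygen and whose C4 carries the ethylene bridge to ring D, racemic at C4 | O=C1C(Br)=CC2(OC)C=C1Oc1c(Cl)cc(cc1Cl)CCc1ccc(OC)c(OC)c1Oc1ccccc1CC2 | intermediate (not isolated)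
18 | macrocyclic 2-aryloxy-6-bromophenol: ring A 3-bromo-4-hydroxy-5-aryloxy, ring B 2,6-dichloro at the ether oxygen, ring C 3,4-dimethoxy | Brc1cc2cc(c1O)Oc1c(Cl)cc(cc1Cl)CCc1ccc(OC)c(OC)c1Oc1ccccc1CC2 | intermediate
19 | macrocyclic methoxyphenol: ring A 3-methoxy-4-hydroxy-5-aryloxy, ring B 2,6-dichloro, ring C 3,4-dimethoxy | COc1cc2cc(c1O)Oc1c(Cl)cc(cc1Cl)CCc1ccc(OC)c(OC)c1Oc1ccccc1CC2 | intermediate
20 | dechlorinated macrocycle: ring A 3-methoxy-4-hydroxy-5-aryloxy, ring B para-phenylene, ring C 3,4-dimethoxy | COc1cc2cc(c1O)Oc1ccc(cc1)CCc1ccc(OC)c(OC)c1Oc1ccccc1CC2 | intermediate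
21 | CNP0114693.0 | Oc1cc2cc(c1O)Oc1ccc(cc1)CCc1ccc(O)c(O)c1Oc1ccccc1CC2 | target

Total step count: 15. Longest linear sequence: 11 steps (from 3 through steps 2, 3, 4, 5, 9, 10, 11, 12, 13, 14 and 15).

Steps most likely to fail

Step 12. Intermolecular phenol coupling may outrun ring closure even at high dilution, and the electron-rich dimethoxy ring C may be oxidised if the anode potential drifts upward. The fallback forms the same C5(ring A)–O–ring B bond by a copper-mediated Ullmann macrocyclisation; it sets out from 8 and rejoins the route at 20.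
- Commercial 5-bromovanillin would be benzylated (BnBr, K2CO3, DMF) to 4-(benzyloxy)-3-bromo-5-methoxybenzaldehyde F1.
- F1 would be reduced (NaBH4, MeOH) to [4-(benzyloxy)-3-bromo-5-methoxyphenyl]methanol F2.
- F2 would be converted with PPh3·HBr in MeCN into [4-(benzyloxy)-3-bromo-5-methoxybenzyl]triphenylphosphonium bromide F3.
- Wittig reaction of F3 with 8 (KOtBu, THF) should give the benzyl-protected bromo bis-stilbene F4.
- Diimide reduction as in step 10 should give the benzyl-protected bromo bis-bibenzyl F5.
- HCl in MeOH should remove the single MOM group to give the open-chain bromoarene–dichlorophenol F6.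
- Intramolecular Ullmann ether synthesis (CuI, N,N-dimethylglycine, Cs2CO3, dioxane, 100 °C, high dilution) should then give the macrocyclic benzyl ether F7; the chlorines are only passengers here.
- H2, Pd/C and Et3N would remove the benzyl group and both chlorines in one operation to give 20.

Step 13. Reductive loss of bromine (hydrodebromination by methoxide/copper) or sluggish substitution on the hindered, electron-rich phenoxide may compete. The fallback is palladium-catalysed borylation and oxidation; it sets out from 18 and rejoins the route at 21.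
- Methylation of 18 (MeI, K2CO3, DMF) would give the macrocyclic bromoanisole F8.
- Miyaura borylation (B2pin2, PdCl2(dppf), KOAc, dioxane, 90 °C) should give the macrocyclic pinacol boronate F9.
- Oxidation (H2O2, NaOH, THF, 0 °C) should give the macrocyclic 3-hydroxy-4-methoxy phenol F10.
- Hydrodechlorination as in step 14 would give the dechlorinated 3-hydroxy-4-methoxy macrocycle F11.
- BBr3 as in step 15 would give 21.

Step 4. The phenoxide–phosphonium may fragment to an ortho-quinone methide with loss of PPh3 and oligomerise instead of olefinating. The fallback exchanges the roles of the two olefination partners, so that the ylide sits on the MOM-capped ring B; it sets out from 2 and 3 and rejoins the route at 6.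
- Reduction of 2 (NaBH4, MeOH) would give [3,5-dichloro-4-(methoxymethoxy)phenyl]methanol F12.
- Appel bromination (CBr4, PPh3) should give 5-(bromomethyl)-1,3-dichloro-2-(methoxymethoxy)benzene F13, which is not isolated.
- Heating with PPh3 should give [3,5-dichloro-4-(methoxymethoxy)benzyl]triphenylphosphonium bromide F14.
- The ylide of F14, used in excess with enough KOtBu to also deprotonate the phenol, would olefinate 3 to give 6.

Further compounds
F1 | step 12 | 4-(benzyloxy)-3-bromo-5-methoxybenzaldehyde | COc1cc(C=O)cc(Br)c1OCc1ccccc1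
F2 | step 12 | [4-(benzyloxy)-3-bromo-5-methoxyphenyl]methanol | COc1cc(CO)cc(Br)c1OCc1ccccc1
F3 | step 12 | [4-(benzyloxy)-3-bromo-5-methoxybenzyl]triphenylphosphonium bromide | COc1cc(C[P+](c2ccccc2)(c2ccccc2)c2ccccc2)cc(Br)c1OCc1ccccc1.[Br-]
F4 | step 12 | benzyl-protected bromo bis-stilbene (ring A 4-benzyloxy-3-bromo-5-methoxy; ring B MOM-protected dichlorophenol), E/Z mixture | COc1cc(C=Cc2ccccc2Oc2c(OC)c(OC)ccc2C=Cc2cc(Cl)c(OCOC)c(Cl)c2)cc(Br)c1OCc1ccccc1
F5 | step 12 | benzyl-protected bromo bis-bibenzyl | COc1cc(CCc2ccccc2Oc2c(OC)c(OC)ccc2CCc2cc(Cl)c(OCOC)c(Cl)c2)cc(Br)c1OCc1ccccc1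
F6 | step 12 | open-chain bromoarene–dichlorophenol | COc1cc(CCc2ccccc2Oc2c(OC)c(OC)ccc2CCc2cc(Cl)c(O)c(Cl)c2)cc(Br)c1OCc1ccccc1
F7 | step 12 | macrocyclic benzyl ether (ring A 3-methoxy-4-benzyloxy-5-aryloxy; ring B 2,6-dichloro; ring C 3,4-dimethoxy) | COc1cc2cc(c1OCc3ccccc3)Oc1c(Cl)cc(cc1Cl)CCc1ccc(OC)c(OC)c1Oc1ccccc1CC2
F8 | step 13 | macrocyclic bromoanisole (ring A 3-bromo-4-methoxy-5-aryloxy; ring B 2,6-dichloro) | Brc1cc2cc(c1OC)Oc1c(Cl)cc(cc1Cl)CCc1ccc(OC)c(OC)c1Oc1ccccc1CC2
F9 | step 13 | macrocyclic pinacol boronate (boron at ring A C3) | CC3(C)OB(OC3(C)C)c1cc2cc(c1OC)Oc1c(Cl)cc(cc1Cl)CCc1ccc(OC)c(OC)c1Oc1ccccc1CC2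
F10 | step 13 | macrocyclic 3-hydroxy-4-methoxy phenol (ring B 2,6-dichloro) | Oc1cc2cc(c1OC)Oc1c(Cl)cc(cc1Cl)CCc1ccc(OC)c(OC)c1Oc1ccccc1CC2
F11 | step 13 | dechlorinated 3-hydroxy-4-methoxy macrocycle | Oc1cc2cc(c1OC)Oc1ccc(cc1)CCc1ccc(OC)c(OC)c1Oc1ccccc1CC2
F12 | step 4 | [3,5-dichloro-4-(methoxymethoxy)phenyl]methanol | OCc1cc(Cl)c(OCOC)c(Cl)c1
F13 | step 4 | 5-(bromomethyl)-1,3-dichloro-2-(methoxymethoxy)benzene | BrCc1cc(Cl)c(OCOC)c(Cl)c1
F14 | step 4 | [3,5-dichloro-4-(methoxymethoxy)benzyl]triphenylphosphonium bromide | COCOc1c(Cl)cc(C[P+](c2ccccc2)(c2ccccc2)c2ccccc2)cc1Cl.[Br-]
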